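The tempting way to compare these flasks is by seconds, but a feed changes what a second is worth, so elapsed time misleads here.

| setting | zeta | epsilon | gamma |
|---|---|---|---|
| starting material | 1.0 mM | 1.0 mM | 1.0 mM (fed, over 50 s) |
| first nucleophile | 1.10 mM (fed, over 50 s) | 1.10 mM | 1.10 mM |
| gas | 0.061 mM (held) | 0.061 mM (held) | 0.061 mM (held) |
| time | 80 s | 80 s | 80 s |
| remark | all else is in the flask from the start; the feed brings no volume worth counting | everything together at the start | all else is in the flask from the start; the feed brings no volume worth counting |

- the flask with the highest amount of side product, in percent of the starting material charged ("all alike" if they lie within 1.5 percentage points) (zeta / epsilon / gamma / all alike)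
- final side product, as a percentage of the starting material charged, in zeta
- final side product, as a percentage of the starting material charged, in epsilon
- final side product, as a percentage of the starting material charged, in gamma

- percentages count the starting material that a species holds: one side product counts as two
- at the start none of second nucleophile is dissolved
- run time (zeta): 80 s

    gas ⇌ second nucleophile, rate k1*(csat - [second nucleophile]) (k1 = 1.3 s⁻¹, csat = 0.061 mM)
    starting material ⇌ intermediate (K2 = 0.0030, k2 = 0.45 s⁻¹)
    starting material + target → side product (k3 = 16 M⁻¹ s⁻¹)
    first nucleophile + intermediate → target (k4 = 3600 M⁻¹ s⁻¹)
    second nucleophile + intermediate → other capture product (k5 = 2600 M⁻¹ s⁻¹)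
    intermediate → decomposed reagent (k6 = 0.0097 s⁻¹)

Starting material opens reversibly to the intermediate, first nucleophile captures that as target, and target attacks starting material to give side product, which holds two starting materials. Starting material is the limiting reagent, 1.0 mM against 1.10 mM, so its balance is: charge = what is left + target + twice side product, small losses apart.

The intermediate returns at 150 s⁻¹, and capture runs at 3.96 s⁻¹ at most, far slower, so the intermediate stands in fast pre-equilibrium with starting material. Target therefore forms with κ = 10.8 M⁻¹ s⁻¹, multiplied by both concentrations. Capture by second nucleophile, 0.159 s⁻¹, is much smaller and is set aside.

Both product-forming steps carry [starting material], so dividing one by the other removes it. What remains is the selectivity factor σ, the side step's constant over κ: 1.48. Let b be the fraction of first nucleophile left. Per charge of first nucleophile, target is p = (b − b^σ)/(σ − 1) and side product is 1 − b − p. This curve needs first nucleophile present from the start, so it serves epsilon and gamma but not zeta, for which this reckoning offers no figure.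

The clock is b = exp(−κ∫[starting material]dt). Holding epsilon's starting material at its charge gives b = 0.421 and side product 61.7%. But the balance then leaves 0.0549 mM, so the charge is no fair mean. A mean of 0.667 mM gives 34.1% and leaves 0.348 mM. But a decay sags below a straight line, so the logarithmic mean, 0.618 mM, is better: b = 0.587 and side product 30.2%.

Gamma's starting material arrives on average 25.0 s late. The same mean over the shortened time gives 16.3%. That is probably low, yet it stands 14 percentage points under epsilon, beyond the margin.

The forecast named epsilon, with 21% in zeta, 30.6% in epsilon and 20.2% in gamma, reasoning that “Feeding delays target build-up”.

The simulation gives epsilon, with 21.4% in zeta, 30.6% in epsilon and 20.2% in gamma.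

Epsilon's reading of 58.7% first nucleophile left at 80.0 s, put on the curve, gives 30.2% side product against the simulated 30.6%. The neighbouring flask is gamma with 4.0 mM of starting material. It keeps 18.0% of its first nucleophile at 80.0 s, less than gamma's 66.2%. With that b, the curve gives 5.78% target and 33.5% side product; the neighbouring flask holds 5.72% target and 33.6% side product.

The constants were chosen freely, and the outcome is calculated.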